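**Plan**

- Retrosynthesis: the C2–Br bond is traced back to the lactam C=O of an oxindole and N1–H to an N-(4-methoxybenzyl) lactam. The C3–C3a bond is then cut, followed by the amide C2–N1 bond and the N–CH2Ar bond, leaving 3,5-dibromoaniline, anisaldehyde and (methylsulfanyl)acetic acid.
- Forward: the benzene ring is bought. N-benzylation, N-acylation and S-oxidation hang the N1–C2–C3–S chain on nitrogen, the five-membered ring (the only ring built) closes by C3–C3a bond formation, and debenzylation plus dehydrative bromination of the lactam deliver the indole.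
- Enabling feature: C3 carries the sulfur and can therefore be an α-acyl thionium carbon. Its partner C3a is ortho to N1, ortho to the C4 bromine and para to the C6 bromine, and is one of two equivalent ortho carbons of the 3,5-dibromoanilide ring, so only one regioisomer can form.
- Stereochemistry: the target is planar and achiral. The sulfur centre of the sulfoxide and C3 of the oxindoles are racemic and disappear on aromatisation.

Key step: step 4

Remark on the chemistry: the target has no stereogenic element, so the single-enantiomer requirement is met trivially; compounds 8, 9, 11 and 12 are carried as racemates.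

**Route**

Step 1
Reactants: 1 3,5-dibromoaniline; 2 4-methoxybenzaldehyde
Product: 4 3,5-dibromo-N-(4-methoxybenzyl)aniline, via aldimine 3 (not isolated)
Conditions: NaBH(OAc)3, AcOH, ClCH2CH2Cl, rt
Reagents that add atoms: none
Why: Reductive amination, in which acetic acid promotes condensation of the weakly basic aniline to aldimine 3 and triacetoxyborohydride reduces it in preference to the aldehyde, while the product N-benzylaniline is too weakly basic to be benzylated again and the aryl bromides are inert to the hydride.

Step 2
Reactants: 4 3,5-dibromo-N-(4-methoxybenzyl)aniline; 5 (methylsulfanyl)acetic acid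
Product: 7 N-(3,5-dibromophenyl)-N-(4-methoxybenzyl)-2-(methylsulfanyl)acetamide, via (methylsulfanyl)acetyl chloride 6 (not isolated)
Conditions: 5, (COCl)2, cat. DMF, CH2Cl2, 0 °C → rt; then 4, pyridine, cat. DMAP, CH2Cl2, 0 °C → rt
Reagents that add atoms: none
Why: N-Acylation by an acid chloride made in the flask (oxalyl chloride/DMF activation), which is reactive enough for an electron-poor secondary aniline, with pyridine/DMAP taking up HCl and the thioether and aryl bromides not interfering.

Step 3
Reactants: 7 N-(3,5-dibromophenyl)-N-(4-methoxybenzyl)-2-(methylsulfanyl)acetamide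
Product: 8 N-(3,5-dibromophenyl)-N-(4-methoxybenzyl)-2-(methylsulfinyl)acetamide (racemic at sulfur)
Conditions: NaIO4, MeOH/H2O, 0 °C → rt
Reagents that add atoms: sodium periodate, [Na+].[O-]I(=O)(=O)=O
Why: Periodate oxidation of a dialkyl sulfide should stop at the sulfoxide and leave the amide and anisyl ring untouched; the new sulfur stereocentre forms as a racemate and is destroyed in step 4.

Step 4
Reactants: 8 N-(3,5-dibromophenyl)-N-(4-methoxybenzyl)-2-(methylsulfinyl)acetamide
Product: 11 (±)-4,6-dibromo-1-(4-methoxybenzyl)-3-(methylsulfanyl)indolin-2-one, via trifluoroacetoxy sulfide 9 (not isolated), via acyl thionium ion 10 (not isolated)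
Conditions: (CF3CO)2O, CH2Cl2 (dilute), 0 °C; then BF3·OEt2, 0 °C → rt; aq NaHCO3 work-up
Reagents that add atoms: none
Why: Trifluoroacetylation of the sulfoxide oxygen and loss of the acidic proton between C=O and sulfur give the Pummerer adduct 9, which boron trifluoride ionises to the α-acyl thionium ion 10; this alkylates the ortho carbon of the N-aryl ring and proton loss restores the arene. The closest known reaction type is the Pummerer cyclisation (intramolecular Friedel–Crafts alkylation) of N-alkyl α-sulfinyl- or α-chloro-α-sulfanyl-acetanilides to 3-(alkylsulfanyl)oxindoles. The five-membered lactam ring closes through the C3–C3a bond in a 5-exo-trig mode with respect to the C=S+ bond (sulfur stays outside the ring), the attacked arene bond lying inside the new ring. The new C3 stereocentre forms without control as a racemate, which is immaterial because C3 becomes sp2 in step 6. The step needs closure on the dibromoaryl ring and not on the anisyl ring: the tertiary anilide prefers the rotamer with the N-aryl group beside the thionium carbon, and the attacked carbon is ortho to nitrogen and ortho/para to the bromines, whereas the benzyl ring offers only carbons meta to OMe for a six-membered ring or a reversible spiro ipso adduct. The thionium ion should form on the amide side only, since the CH2 between carbonyl and sulfur is far more acidic than S-methyl, and dilution suppresses intermolecular alkylation of the anisyl ring.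

Step 5
Reactants: 11 (±)-4,6-dibromo-1-(4-methoxybenzyl)-3-(methylsulfanyl)indolin-2-one
Product: 12 (±)-4,6-dibromo-3-(methylsulfanyl)indolin-2-one
Conditions: CF3SO3H, anisole, CF3CO2H, 0 °C → rt (argon)
Reagents that add atoms: none
Why: Acidolytic N-debenzylation of a 4-methoxybenzyl lactam, in which the O-protonated lactam ionises to the 4-methoxybenzyl cation that anisole captures irreversibly (Friedel–Crafts), while the aryl bromides and the thioether tolerate the non-oxidising acid.

Step 6
Reactants: 12 (±)-4,6-dibromo-3-(methylsulfanyl)indolin-2-one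
Product: 13 2,4,6-tribromo-3-(methylsulfanyl)-1H-indole
Conditions: POBr3, imidazole, ClCH2CH2Cl, 80 °C; aq NaHCO3 work-up
Reagents that add atoms: phosphorus oxybromide, O=P(Br)(Br)Br
Why: Vilsmeier–Haack-type dehydrative bromination of a lactam, in which POBr3 phosphorylates the lactam oxygen, bromide displaces the phosphate at C2 through the 2-bromo-3H-indole stage, and loss of the C3 proton aromatises the pyrrole ring and erases the C3 stereocentre.

**Compound list**

1 | 3,5-dibromoaniline | Nc1cc(Br)cc(Br)c1 | starting material
2 | 4-methoxybenzaldehyde | COc1ccc(C=O)cc1 | starting material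
3 | (E)-N-(3,5-dibromophenyl)-1-(4-methoxyphenyl)methanimine (formed in the flask, not isolated) | COc1ccc(/C=N/c2cc(Br)cc(Br)c2)cc1 | intermediate
4 | 3,5-dibromo-N-(4-methoxybenzyl)aniline | COc1ccc(CNc2cc(Br)cc(Br)c2)cc1 | intermediate
5 | (methylsulfanyl)acetic acid | CSCC(=O)O | starting material
6 | (methylsulfanyl)acetyl chloride (formed in the flask, not isolated) | CSCC(=O)Cl | intermediate
7 | N-(3,5-dibromophenyl)-N-(4-methoxybenzyl)-2-(methylsulfanyl)acetamide | CSCC(=O)N(Cc1ccc(OC)cc1)c1cc(Br)cc(Br)c1 | intermediate
8 | N-(3,5-dibromophenyl)-N-(4-methoxybenzyl)-2-(methylsulfinyl)acetamide (racemic at sulfur) | CS(=O)CC(=O)N(Cc1ccc(OC)cc1)c1cc(Br)cc(Br)c1 | intermediate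
9 | 2-[(3,5-dibromophenyl)(4-methoxybenzyl)amino]-1-(methylsulfanyl)-2-oxoethyl trifluoroacetate (racemic; formed in the flask, not isolated) | CSC(OC(=O)C(F)(F)F)C(=O)N(Cc1ccc(OC)cc1)c1cc(Br)cc(Br)c1 | intermediate
10 | {2-[(3,5-dibromophenyl)(4-methoxybenzyl)amino]-2-oxoethylidene}(methyl)sulfonium trifluoroacetate (formed in the flask, not isolated) | C[S+]=CC(=O)N(Cc1ccc(OC)cc1)c1cc(Br)cc(Br)c1.[O-]C(=O)C(F)(F)F | intermediate
11 | (±)-4,6-dibromo-1-(4-methoxybenzyl)-3-(methylsulfanyl)indolin-2-one | CSC1C(=O)N(Cc2ccc(OC)cc2)c2cc(Br)cc(Br)c21 | intermediate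
12 | (±)-4,6-dibromo-3-(methylsulfanyl)indolin-2-one | CSC1C(=O)Nc2cc(Br)cc(Br)c21 | intermediate
13 | 2,4,6-tribromo-3-(methylsulfanyl)-1H-indole | CSc1c(Br)[nH]c2cc(Br)cc(Br)c12 | target

**Count**

Total steps: 6. Longest linear sequence: 6 steps (from 1).

**Steps most likely to fail**

Step 4. Capture of the thionium ion by the doubly brominated ring may be too slow. In that case attack on the anisyl ring (ipso or intermolecular), Lewis-acid debenzylation, or hydrolysis of the Pummerer adduct at work-up could outrun ring closure. The fallback gives up the electrophilic closure for a Gassman-type sigmatropic ortho-alkylation, which needs neither an N-substituent nor a nucleophilic arene. It sets out from 1: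
- tert-butyl hypochlorite (CH2Cl2, −65 °C) gives N-chloro-3,5-dibromoaniline F1;
- ethyl (methylsulfanyl)acetate converts this into (3,5-dibromoanilino)(2-ethoxy-2-oxoethyl)(methyl)sulfonium chloride F2;
- triethylamine triggers the Sommelet–Hauser [2,3]-shift to ethyl 2-(2-amino-4,6-dibromophenyl)-2-(methylsulfanyl)acetate F3 (both ortho carbons of 1 are equivalent);
- dilute HCl closes the lactam to 12, where the route is rejoined before step 6.

Step 5. Cleavage of the N–benzyl bond of the N-aryl lactam may remain incomplete under acid mild enough for the substrate. Stronger acid invites transfer of the methylsulfanyl group to the scavenger or re-benzylation. The fallback changes the nitrogen substituent to the more acid-labile 2,4-dimethoxybenzyl group and sets out from 1: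
- reductive amination with 2,4-dimethoxybenzaldehyde (as in step 1) passes through (E)-N-(3,5-dibromophenyl)-1-(2,4-dimethoxyphenyl)methanimine F4 and gives 3,5-dibromo-N-(2,4-dimethoxybenzyl)aniline F5;
- acylation with 6 (generated from 5 as in step 2) gives N-(3,5-dibromophenyl)-N-(2,4-dimethoxybenzyl)-2-(methylsulfanyl)acetamide F6;
- periodate oxidation gives N-(3,5-dibromophenyl)-N-(2,4-dimethoxybenzyl)-2-(methylsulfinyl)acetamide F7;
- trifluoroacetic anhydride without Lewis acid (to spare the benzyl group) leads through 2-[(3,5-dibromophenyl)(2,4-dimethoxybenzyl)amino]-1-(methylsulfanyl)-2-oxoethyl trifluoroacetate F8 and {2-[(3,5-dibromophenyl)(2,4-dimethoxybenzyl)amino]-2-oxoethylidene}(methyl)sulfonium trifluoroacetate F9 to (±)-4,6-dibromo-1-(2,4-dimethoxybenzyl)-3-(methylsulfanyl)indolin-2-one F10;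
- trifluoroacetic acid/anisole at room temperature, without triflic acid, then releases 12, where the route is rejoined.

Step 6. O-Activation of the lactam by POBr3 may stall. The electron-rich 2-bromo-3-sulfanylindole may also degrade under the hot acidic conditions (protodebromination, oxidative coupling at C3, attack at sulfur). The fallback separates removal of the carbonyl oxygen from introduction of bromine and sets out from 12:
- DIBAL-H (CH2Cl2, −78 → 0 °C) reduces the lactam to 4,6-dibromo-3-(methylsulfanyl)indolin-2-ol F11 (mixture of diastereomers);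
- on mildly acidic work-up this loses water to give 4,6-dibromo-3-(methylsulfanyl)-1H-indole F12;
- N-bromosuccinimide (CH2Cl2, 0 °C) brominates the only free pyrrole carbon, C2, to give 13, the end of the route.

**Further compounds**

F1 | step 4 | N-chloro-3,5-dibromoaniline | ClNc1cc(Br)cc(Br)c1
F2 | step 4 | (3,5-dibromoanilino)(2-ethoxy-2-oxoethyl)(methyl)sulfonium chloride | CCOC(=O)C[S+](C)Nc1cc(Br)cc(Br)c1.[Cl-]
F3 | step 4 | ethyl 2-(2-amino-4,6-dibromophenyl)-2-(methylsulfanyl)acetate | CCOC(=O)C(SC)c1c(N)cc(Br)cc1Br
F4 | step 5 | (E)-N-(3,5-dibromophenyl)-1-(2,4-dimethoxyphenyl)methanimine | COc1ccc(/C=N/c2cc(Br)cc(Br)c2)c(OC)c1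
F5 | step 5 | 3,5-dibromo-N-(2,4-dimethoxybenzyl)aniline | COc1ccc(CNc2cc(Br)cc(Br)c2)c(OC)c1
F6 | step 5 | N-(3,5-dibromophenyl)-N-(2,4-dimethoxybenzyl)-2-(methylsulfanyl)acetamide | CSCC(=O)N(Cc1ccc(OC)cc1OC)c1cc(Br)cc(Br)c1
F7 | step 5 | N-(3,5-dibromophenyl)-N-(2,4-dimethoxybenzyl)-2-(methylsulfinyl)acetamide | CS(=O)CC(=O)N(Cc1ccc(OC)cc1OC)c1cc(Br)cc(Br)c1
F8 | step 5 | 2-[(3,5-dibromophenyl)(2,4-dimethoxybenzyl)amino]-1-(methylsulfanyl)-2-oxoethyl trifluoroacetate | CSC(OC(=O)C(F)(F)F)C(=O)N(Cc1ccc(OC)cc1OC)c1cc(Br)cc(Br)c1
F9 | step 5 | {2-[(3,5-dibromophenyl)(2,4-dimethoxybenzyl)amino]-2-oxoethylidene}(methyl)sulfonium trifluoroacetate | C[S+]=CC(=O)N(Cc1ccc(OC)cc1OC)c1cc(Br)cc(Br)c1.[O-]C(=O)C(F)(F)F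
F10 | step 5 | (±)-4,6-dibromo-1-(2,4-dimethoxybenzyl)-3-(methylsulfanyl)indolin-2-one | CSC1C(=O)N(Cc2ccc(OC)cc2OC)c2cc(Br)cc(Br)c21
F11 | step 6 | 4,6-dibromo-3-(methylsulfanyl)indolin-2-ol | CSC1C(O)Nc2cc(Br)cc(Br)c21
F12 | step 6 | 4,6-dibromo-3-(methylsulfanyl)-1H-indole | CSc1c[nH]c2cc(Br)cc(Br)c12
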